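**Retrosynthetic overview**
1. The target comes from Yamaguchi acylation of the C8‑OH core alcohol 31 with (E)‑N‑methylurocanic acid. The oxa‑bridged hemiketal comes from MnO2 oxidation of a bis‑allylic alcohol to a Z‑dienone, followed by acetonide removal, which lets the tertiary alcohol close onto the ketone.
2. The 10‑membered carbocycle is closed by an intramolecular Nozaki–Hiyama–Kishi (NHK) coupling of a (Z)‑α‑iodoenoate with a Z‑enal. The ketone‑level n‑carbon is set after the closure, so the new carbinol stereocentre never matters.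
3. The syn‑diol with the quaternary methyl carbinol (j, k) comes from a new Zn‑ProPhenol aldol of acetoin with a cyclohexene‑acetaldehyde. The methyl ketone is then converted to the Z‑enal through a terminal alkyne.
4. The cyclohexene (c, d, h) comes from (S)‑carvone by trans‑alkylation, epoxidation/Wharton transposition and a suprafacial Johnson–Claisen.
5. Ring order: cyclohexene (pre‑existing), then the 10‑membered ring (NHK), then the oxa‑bridge (hemiketalisation).

Assumptions:
- (S)‑(+)‑Carvone is commercial.
- The ProPhenol enantiomer used is assumed to be the one that gives the required (S)‑configured secondary carbinol j.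
- Racemic acetoin is usable because its Zn‑enediolate is achiral.

**Route**

Step 1
Reactants: 1 (S)‑carvone
Product: 2 (S)‑carvotanacetone
Conditions: H2 (1 atm), RhCl(PPh3)3, benzene/EtOH, rt
Reagents that add atoms: none
Why: Wilkinson hydrogenation reduces only the 1,1‑disubstituted isopropenyl group and leaves the enone C=C, so the C5 stereocentre (d) is retained and becomes the isopropyl carbon.

Step 2
Reactants: 2; 3 benzyl chloromethyl ether
Product: 4 6‑(benzyloxymethyl)‑5‑isopropyl‑2‑methylcyclohex‑2‑enone, CH2OBn trans to iPr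
Conditions: LDA, THF, –78 °C; then 3, HMPA, –78 → –30 °C
Reagents that add atoms: BOMCl, ClCOCc1ccccc1
Why: Kinetic enolate alkylation occurs at C6 (the only enolisable α‑carbon) by axial attack anti to the C5 isopropyl, which sets c.

Step 3
Reactants: 4; 5 hydrogen peroxide
Product: 6 α,β‑epoxy ketone, epoxide O anti to iPr
Conditions: 30% aq. H2O2, cat. NaOH, MeOH, 0 °C
Reagents that add atoms: H2O2, OO
Why: Weitz–Scheffer epoxidation by axial attack of HOO– anti to the C5 group; the basic medium also equilibrates the C6 centre to the trans (diequatorial) isomer.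

Step 4
Reactants: 6
Product: 7 allylic alcohol with C1=C2(Me) and C3–OH (OH anti to iPr)
Conditions: N2H4·H2O, cat. AcOH, MeOH, 0 °C → rt
Reagents that add atoms: none (hydrazine is lost as N2)
Why: Wharton transposition moves the alkene into the former carbonyl position, and the C3–O bond, and hence its face, is retained.

Step 5
Reactants: 7
Product: 8 diol (free CH2OH and free allylic OH)
Conditions: LiDBB, THF, –78 °C; NH4Cl
Reagents that add atoms: none
Why: Dissolving‑metal‑type debenzylation leaves the trisubstituted alkene intact.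

Step 6
Reactants: 8; 9 TBDPSCl
Product: 10 primary TBDPS ether, secondary allylic OH free
Conditions: TBDPSCl, imidazole, DMF, 0 °C → rt
Reagents that add atoms: TBDPSCl, CC(C)(C)[Si](Cl)(c1ccccc1)c1ccccc1
Why: The primary alcohol is silylated selectively over the hindered secondary allylic alcohol.

Step 7
Reactants: 10; 11 triethyl orthoacetate
Product: 12 ethyl ester, CH2CO2Et on C1 (h) cis to CH2OTBDPS, alkene now C2(Me)=C3
Conditions: MeC(OEt)3 (10 equiv), cat. EtCO2H, 140 °C, sealed tube
Reagents that add atoms: MeC(OEt)3, CC(OCC)(OCC)OCC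
Why: Johnson–Claisen [3,3] rearrangement is suprafacial, so it delivers the new C–C bond to C1 on the face of the C3–O bond (anti to iPr, cis to the C6 substituent). This sets h and transposes the alkene to the target's g=f position.

Step 8
Reactants: 12
Product: 13 aldehyde, h–CH2–CHO
Conditions: DIBAL‑H (1.1 equiv), CH2Cl2, –78 °C; Rochelle salt
Reagents that add atoms: none
Why: Low‑temperature DIBAL stops at the aldehyde and leaves the TBDPS ether and the alkene untouched.

Step 9
Reactants: 13; 14 acetoin
Product: 15 syn‑2,3‑dihydroxy‑3‑methyl ketone (j S, k R in this compound), R–CH(OH)–C(OH)(CH3)–C(=O)CH3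
Conditions: ProPhenol (10 mol%, the enantiomer that delivers 15), Et2Zn (20 mol%), Ph3P=S (10 mol%), 4 Å MS, THF, rt; acetoin (5 equiv)
Reagents that add atoms: acetoin, CC(=O)C(C)O
Why: Proposed new method: a dinuclear Zn‑ProPhenol catalyst binds acetoin as a symmetrical, Z‑chelated Zn‑enediolate. Its tertiary carbinol carbon attacks the second Zn‑activated aldehyde through a closed Zimmerman–Traxler‑type transition state. This gives the syn‑diol (j and k set together, ligand controlling both faces) with a fully substituted carbinol centre that cannot epimerise, and racemic acetoin is fine because the enediolate is achiral. The closest known reaction is the Zn‑ProPhenol direct aldol of α‑hydroxy ketones such as hydroxyacetophenone, which has not been shown for a tertiary carbinol nucleophile.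

Step 10
Reactants: 15; 16 2,2‑dimethoxypropane
Product: 17 acetonide of the j,k‑diol
Conditions: Me2C(OMe)2 (10 equiv), cat. PPTS, CH2Cl2, rt
Reagents that add atoms: 2,2‑dimethoxypropane, COC(C)(C)OC
Why: Acid‑catalysed ketalisation protects both hydroxyls so that they survive the strongly basic alkyne chemistry, and the j and k stereocentres are untouched.

Step 11
Reactants: 17
Product: 18 terminal alkyne, k–C≡CH
Conditions: (1) LDA (1.2 equiv), THF, –78 °C; ClP(O)(OEt)2; (2) LDA (3 equiv), –78 → 0 °C; NH4Cl
Reagents that add atoms: none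
Why: Negishi enol‑phosphate route from a methyl ketone; only the methyl side is enolisable, and the quaternary k is not affected.

Step 12
Reactants: 18; 19 triethyl orthoformate
Product: 20 propargylic diethyl acetal, k–C≡C–CH(OEt)2
Conditions: EtMgBr, THF, 50 °C; then HC(OEt)3 (5 equiv), 65 °C
Reagents that add atoms: HC(OEt)3, CCOC(OCC)OCC
Why: Bodroux–Chichibabin coupling of the alkynyl Grignard with orthoformate installs the protected n‑aldehyde carbon.

Step 13
Reactants: 20
Product: 21 Z‑enal diethyl acetal, k–CH=CH–CH(OEt)2 (Z)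
Conditions: H2 (1 atm), Lindlar catalyst, quinoline, EtOAc, rt
Reagents that add atoms: none
Why: Lindlar semihydrogenation adds H2 syn to give the Z‑alkene (l=m) and leaves the trisubstituted ring alkene alone.

Step 14
Reactants: 21
Product: 22 primary alcohol, c–CH2OH
Conditions: TBAF, THF, 0 °C → rt
Reagents that add atoms: none
Why: Fluoride removes the silyl ether while the acetal and acetonide are stable.

Step 15
Reactants: 22
Product: 23 aldehyde, c–CHO
Conditions: Dess–Martin periodinane, NaHCO3, CH2Cl2, 0 °C
Reagents that add atoms: none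
Why: Buffered Dess–Martin oxidation avoids acid and so minimises epimerisation of the α‑stereocentre c.

Step 16
Reactants: 24 trimethyl phosphonoacetate; 25 iodine
Product: 26 methyl 2‑(dimethoxyphosphoryl)‑2‑iodoacetate
Conditions: NaH, THF, 0 °C; then I2, –78 → 0 °C
Reagents that add atoms: I2, II
Why: The stabilised phosphonate carbanion is iodinated by I2 (α‑halogenation); the reagent is used immediately.

Step 17
Reactants: 23; 26
Product: 27 (Z)‑α‑iodoenoate with c–CH=C(I)CO2Me (I cis to c, ester trans to c)
Conditions: 26, iPrMgBr, THF, –78 → –20 °C; add 23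
Reagents that add atoms: phosphonate 26, COC(=O)C(I)P(=O)(OC)OC (supplies the =C(I)CO2Me unit)
Why: In the Horner–Wadsworth–Emmons olefination the Mg‑chelated α‑halo phosphonate gives the alkene with the ester trans to the aldehyde substituent, which is the Z‑iodide and the geometry the target needs after I→Cr replacement.

Step 18
Reactants: 27
Product: 28 Z‑enal, k–CH=CH–CHO
Conditions: TESOTf, 2,4,6‑collidine, CH2Cl2, 0 °C; then H2O
Reagents that add atoms: water, O
Why: Fujioka acetal cleavage via the collidinium salt unmasks the aldehyde selectively in the presence of the acetonide, and the Z‑enal is preserved under near‑neutral conditions.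

Step 19
Reactants: 28
Product: 29 ten‑membered macrocyclic bis‑allylic alcohol (n‑epimeric mixture), a–n bond formed
Conditions: CrCl2 (10 equiv), cat. NiCl2, DMF, 0.002 M, syringe‑pump addition, rt
Reagents that add atoms: none
Why: Intramolecular Nozaki–Hiyama–Kishi coupling of the vinyl‑Cr species (alkene geometry retained, so n is cis to c and the ester trans) adds to the aldehyde; the new n carbinol centre is erased in the next step.

Step 20
Reactants: 29
Product: 30 Z‑dienone, acetonide intact
Conditions: MnO2 (30 equiv), CH2Cl2, rt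
Reagents that add atoms: none
Why: MnO2 oxidises the doubly allylic alcohol chemoselectively, which removes the n stereocentre.

Step 21
Reactants: 30
Product: 31 core hemiketal alcohol (8‑O‑desacylsarcodictyin A)
Conditions: AcOH/H2O/THF (3:1:1), 40 °C
Reagents that add atoms: water, O
Why: Acetonide hydrolysis frees the tertiary k‑OH, which adds to the cis‑enone carbonyl (oxa‑Michael‑type hemiketalisation), and the bridge fixes the configuration at n.

Step 22
Reactants: 32 1‑methylimidazole‑4‑carbaldehyde; 33 malonic acid
Product: 34 (E)‑3‑(1‑methylimidazol‑4‑yl)acrylic acid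
Conditions: pyridine, cat. piperidine, 100 °C
Reagents that add atoms: malonic acid, OC(=O)CC(=O)O
Why: Knoevenagel–Doebner condensation with decarboxylation gives the E‑acrylic acid.

Step 23
Reactants: 31; 34; 35 2,4,6‑trichlorobenzoyl chloride
Product: 36 sarcodictyin A
Conditions: 34, Et3N, 35, THF, rt; then 31, DMAP, toluene, rt
Reagents that add atoms: none (the acyl group comes from 34; the trichlorobenzoate is lost)
Why: Yamaguchi esterification acylates the secondary j‑OH, and the tertiary hemiketal OH is too hindered to compete.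

**Compound list**

1 | (S)‑(+)‑carvone | CC1=CC[C@@H](CC1=O)C(C)=C | starting material
2 | (S)‑carvotanacetone | CC1=CC[C@@H](CC1=O)C(C)C | intermediate
3 | benzyl chloromethyl ether | ClCOCc1ccccc1 | starting material
4 | 6‑(benzyloxymethyl) enone, trans to iPr | CC1=CC[C@H](C(C)C)[C@@H](COCc2ccccc2)C1=O | intermediate
5 | hydrogen peroxide | OO | starting material
6 | epoxy ketone | C[C@]12O[C@H]1C[C@H](C(C)C)[C@@H](COCc3ccccc3)C2=O | intermediate
7 | allylic alcohol (Wharton) | CC1=C[C@H](COCc2ccccc2)[C@@H](C(C)C)C[C@@H]1O | intermediate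
8 | diol | CC1=C[C@H](CO)[C@@H](C(C)C)C[C@@H]1O | intermediate
9 | TBDPSCl | CC(C)(C)[Si](Cl)(c1ccccc1)c1ccccc1 | starting material
10 | TBDPS ether | CC1=C[C@H](CO[Si](c2ccccc2)(c2ccccc2)C(C)(C)C)[C@@H](C(C)C)C[C@@H]1O | intermediate
11 | triethyl orthoacetate | CC(OCC)(OCC)OCC | starting material
12 | Claisen ester | CCOC(=O)C[C@H]1C(C)=CC[C@H](C(C)C)[C@H]1CO[Si](c1ccccc1)(c1ccccc1)C(C)(C)C | intermediate
13 | aldehyde | O=CC[C@H]1C(C)=CC[C@H](C(C)C)[C@H]1CO[Si](c1ccccc1)(c1ccccc1)C(C)(C)C | intermediate
14 | acetoin | CC(=O)C(C)O | starting material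
15 | aldol diol ketone | CC(=O)[C@](C)(O)[C@@H](O)C[C@H]1C(C)=CC[C@H](C(C)C)[C@H]1CO[Si](c1ccccc1)(c1ccccc1)C(C)(C)C | intermediate
16 | 2,2‑dimethoxypropane | COC(C)(C)OC | starting material
17 | acetonide ketone | CC(=O)[C@]1(C)OC(C)(C)O[C@H]1C[C@H]2C(C)=CC[C@H](C(C)C)[C@H]2CO[Si](c3ccccc3)(c3ccccc3)C(C)(C)C | intermediate
18 | terminal alkyne | C#C[C@]1(C)OC(C)(C)O[C@H]1C[C@H]2C(C)=CC[C@H](C(C)C)[C@H]2CO[Si](c3ccccc3)(c3ccccc3)C(C)(C)C | intermediate
19 | triethyl orthoformate | CCOC(OCC)OCC | starting material
20 | propargylic acetal | CCOC(OCC)C#C[C@]1(C)OC(C)(C)O[C@H]1C[C@H]2C(C)=CC[C@H](C(C)C)[C@H]2CO[Si](c3ccccc3)(c3ccccc3)C(C)(C)C | intermediate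
21 | Z‑enal acetal | CCOC(OCC)/C=C\[C@]1(C)OC(C)(C)O[C@H]1C[C@H]2C(C)=CC[C@H](C(C)C)[C@H]2CO[Si](c3ccccc3)(c3ccccc3)C(C)(C)C | intermediate
22 | primary alcohol | CCOC(OCC)/C=C\[C@]1(C)OC(C)(C)O[C@H]1C[C@H]2C(C)=CC[C@H](C(C)C)[C@H]2CO | intermediate
23 | aldehyde | CCOC(OCC)/C=C\[C@]1(C)OC(C)(C)O[C@H]1C[C@H]2C(C)=CC[C@H](C(C)C)[C@H]2C=O | intermediate
24 | trimethyl phosphonoacetate | COC(=O)CP(=O)(OC)OC | starting material
25 | iodine | II | starting material
26 | methyl 2‑iodo‑2‑(dimethoxyphosphoryl)acetate | COC(=O)C(I)P(=O)(OC)OC | intermediate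
27 | (Z)‑α‑iodoenoate | CCOC(OCC)/C=C\[C@]1(C)OC(C)(C)O[C@H]1C[C@H]2C(C)=CC[C@H](C(C)C)[C@H]2/C=C(\I)C(=O)OC | intermediate
28 | Z‑enal | O=C/C=C\[C@]1(C)OC(C)(C)O[C@H]1C[C@H]2C(C)=CC[C@H](C(C)C)[C@H]2/C=C(\I)C(=O)OC | intermediate
29 | macrocyclic alcohol (n‑epimers) | COC(=O)/C1=C/[C@@H]2[C@@H](C(C)C)CC=C(C)[C@@H]2C[C@@H]3OC(C)(C)O[C@@]3(C)/C=C\C1O | intermediate
30 | macrocyclic Z‑dienone acetonide | COC(=O)/C1=C/[C@@H]2[C@@H](C(C)C)CC=C(C)[C@@H]2C[C@@H]3OC(C)(C)O[C@@]3(C)/C=C\C1=O | intermediate
31 | core hemiketal alcohol | COC(=O)/C1=C/[C@@H]2[C@@H](C(C)C)CC=C(C)[C@@H]2C[C@H](O)[C@]2(C)C=C[C@@]1(O)O2 | intermediate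
32 | 1‑methylimidazole‑4‑carbaldehyde | Cn1cnc(C=O)c1 | starting material
33 | malonic acid | OC(=O)CC(=O)O | starting material
34 | (E)‑3‑(1‑methylimidazol‑4‑yl)acrylic acid | Cn1cnc(/C=C/C(=O)O)c1 | intermediate
35 | 2,4,6‑trichlorobenzoyl chloride | O=C(Cl)c1c(Cl)cc(Cl)cc1Cl | starting material
36 | sarcodictyin A | COC(=O)/C1=C/[C@@H]2[C@@H](C(C)C)CC=C(C)[C@@H]2C[C@H](OC(=O)/C=C/c2cn(C)cn2)[C@]2(C)C=C[C@@]1(O)O2 | target

**Totals:** 23 steps in all, including two short branch steps (16 and 22). The longest linear sequence is 21 steps (1–15, 17–21, 23).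

**Three steps most likely to fail**
1. **Step 9 (proposed new aldol).** Acetoin may not react at its tertiary carbinol carbon, and retro‑aldol or dr/ee problems are possible. Fallback: Seebach aldol of the (S)‑lactic‑acid‑derived 2‑tBu‑5‑methyl‑1,3‑dioxolan‑4‑one enolate with 13 (known chemistry). Then open the dioxolanone to the acetonide aldehyde (methanolysis, acetonide formation, DIBAL) and use Ohira–Bestmann alkynylation to re‑enter at 18.
2. **Step 19 (NHK macrocyclisation).** The strained cis,cis ten‑membered ring may give oligomers. Fallback: close the ring by macro‑RCM instead. Use an HWE reagent carrying a –CH(OTBS)CH=CH2 group in Step 17, make k–CH=CH2 by oxidation and methylenation in place of the alkyne, close with Hoveyda–Grubbs II, then remove the silyl group and oxidise with MnO2 to rejoin at 30.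
3. **Step 7 (Johnson–Claisen at hindered C1, cis to CH2OTBDPS).** Steric congestion may cause low conversion or decomposition. Fallback: Horner–Wadsworth–Emmons olefination of ketone 4 with triethyl phosphonoacetate, then 1,4‑reduction of the exocyclic dienoate (Mg/MeOH) and separation of the diastereomers. Then swap Bn for TBDPS (LiDBB, TBDPSCl) to give ester 12.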